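Numbering used throughout: 1 acacetin, 2 prenyl bromide, 3 7-O-prenylacacetin, 4 tert-butyldimethylsilyl chloride, 5 the 5-silyl ether of 3, 6 trimethyl borate, 7 the 3-lithio derivative of 5, 8 the C3 dimethyl boronate, 9 the silylated flavonol, 10 the target.

## Analysis of the target

Target 10 is a flavonol: a 4H-chromen-4-one (benzo ring A fused to pyranone ring C) with a 4-methoxyphenyl group (ring B) at C2, hydroxyl groups at C3 and C5, and a 3-methylbut-2-enyl (prenyl) ether at O7. It has no stereocentre and no stereogenic double bond, because the alkene terminus carries two methyl groups; the whole problem is one of chemo- and regioselectivity. Four oxygen substituents must end up differentiated: a methyl ether on ring B, a prenyl ether at O7, and free hydroxyls at C3 and C5, both hydrogen-bonded to the C4 carbonyl. The aryl prenyl ether is the sensitive group: acid cleaves or cyclises it, hydrogen over palladium reduces or cleaves it, electrophilic oxidants epoxidise it, and strong heating rearranges it. The flavonol enol is also prone to oxidative degradation if left as its anion in air. The difficulty is therefore to introduce the C3 oxygen without an electrophilic oxidant and to free the phenols without acid or hydrogen. The plan rests on one feature: removing the C3 hydroxyl from 10 leaves ether 3, the 7-prenyl ether of the commercial flavone acacetin 1, in which C3 carries the only hydrogen of ring C, directly beside the C4 carbonyl.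

## Retrosynthetic reasoning

**10 back to 9 (O5–Si).** The 5-hydroxyl of 10 is masked as the tert-butyldimethylsilyl ether 9. The cut is placed here because this phenol is acidic and would interfere with the organolithium chemistry that precedes it. A silyl ether is chosen because its removal by a fluoride source needs neither acid nor hydrogen, the two conditions the prenyl ether cannot tolerate. The forward reaction only has to break one Si–O bond under near-neutral conditions.

**9 back to 5 (C3–O), via 8 and 7.** The C3–O bond is the one bond that separates the target skeleton from a commercial flavone, so it is cut next. Forming it by an electrophilic epoxidation of C2=C3 would compete with the more electron-rich prenyl alkene. Instead the bond is made with inverted polarity: C3 becomes a carbanion (7), is captured on boron by trimethyl borate 6 to give boronate 8, and the C–B bond is converted into C–O by a nucleophilic peroxy oxidant. The forward reaction must remove C3–H selectively in the presence of the aryl hydrogens at C6 and C8 and the allylic ether hydrogens, and must oxidise boron without touching the alkene.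

**5 back to 3 and 4 (O5–Si).** The silyl group of 5 comes from tert-butyldimethylsilyl chloride 4. Protection is needed because a free 5-hydroxyl would consume base and, as a lithium phenoxide chelated to the C4 carbonyl, would lower the acidity of C3–H. The forward reaction must overcome the strong hydrogen bond between the 5-hydroxyl and the carbonyl, which is done by forming the phenoxide first.

**3 back to 1 and 2 (O7–C).** The prenyl ether bond is cut to give acacetin 1 and prenyl bromide 2. The cut is safe at this early stage because 1 has only two hydroxyls of very different reactivity: the 7-hydroxyl is acidic and free, the 5-hydroxyl is chelated. Prenylating here, rather than at the end, avoids any competition from the C3 hydroxyl. The forward reaction is a mono-alkylation with a mild carbonate base.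

## Alternatives that were turned down

**Alternative 1: ring A built onto a pyranone.** The disconnection cuts C8–C8a and C4a–C5, so that ring A is assembled last. In the forward direction 1-methoxy-1,3-bis(trimethylsilyloxy)buta-1,3-diene A3 would add across C5=C6 of 5-bromo-3-(methoxymethoxy)-2-(4-methoxyphenyl)-4H-pyran-4-one A2. The nucleophilic CH2 terminus of A3 bonds to the oxygen-bearing C6 and the ketene acetal carbon bonds to the brominated C5. Loss of HBr and methoxytrimethylsilane then aromatises the new ring to 5,7-dihydroxy-3-(methoxymethoxy)-2-(4-methoxyphenyl)-4H-chromen-4-one A1.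

- For it: the C3 oxygen is present from the start, so its position is never in doubt; no finished flavone is exposed to a strong base; and A1 emerges with the 5- and 7-hydroxyls free and already differentiated by chelation. On these points it is stronger than the chosen route, and it would also allow variation of ring A.
- Against it: A2 is not commercial and would need some three to four steps. The C5=C6 bond of a 4-pyranone is a donor-substituted, poorly electrophilic alkene, so the ring-forming step is uncertain. After A1, prenylation at O7 and removal of the acetal at O3 would still follow, and acetal cleavage needs acid in the presence of the prenyl ether.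
- Comparison: roughly seven or more steps against four. The chosen strategy offers in exchange a complete carbon skeleton bought as acacetin 1 and a deprotection by fluoride that the prenyl ether tolerates.

**Alternative 2: carbonyl-directed C5–H hydroxylation of a 5-deoxyflavonol.** The disconnection cuts the C5–O bond. In the forward direction 2-(4-methoxyphenyl)-4-oxo-4H-chromene-3,7-diyl bis(2,2-dimethylpropanoate) A5 would be treated with [RuCl2(p-cymene)]2 (a divalent ruthenium precatalyst) and K2S2O8 in trifluoroacetic acid and its anhydride. The C4 carbonyl would direct metalation to the peri C5–H through a five-membered ruthenacycle, and work-up would reveal 5-hydroxy-2-(4-methoxyphenyl)-4-oxo-4H-chromene-3,7-diyl bis(2,2-dimethylpropanoate) A4.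

- For it: A5 derives from inexpensive aromatic building blocks by aldol condensation, an oxidative cyclisation of the Algar–Flynn–Oyamada type that reliably installs the C3 hydroxyl, and acylation. No cryogenic organolithium is needed and the oxidation is catalytic. On cost of materials and on the certainty of the C3 oxygen it is stronger.
- Against it: the medium is strongly acidic and oxidising, so the prenyl ether cannot be present and must be introduced afterwards. That requires removing both esters and then alkylating O7 selectively against the free C3 hydroxyl, a smaller reactivity gap than 7-OH against 5-OH. The electron-rich ring B is exposed to persulfate, and the ester carbonyls offer competing directing sites.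
- Comparison: about six steps and a late selectivity problem, against four steps in which the prenyl group is installed while only one hydroxyl can react.

**Alternative 3: Friedel–Crafts closure of ring C at C4–C4a.** The disconnection cuts C4–C4a. In the forward direction (E)-2-(benzyloxy)-3-[3,5-bis(benzyloxy)phenoxy]-3-(4-methoxyphenyl)prop-2-enoic acid A7 would be activated as a mixed anhydride with trifluoroacetic anhydride. Its acyl carbon would attack the ortho carbon of the phenoxy ring to give 3,5,7-tris(benzyloxy)-2-(4-methoxyphenyl)-4H-chromen-4-one A6.

- For it: the phloroglucinol-type ring is highly activated and its two ortho positions are equivalent, so there is no regiochemical question; the closure is metal-free and scalable; the C3 oxygen is again built in. On the robustness of the ring-forming step itself it is at least as strong as the chosen key step.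
- Against it: A7 needs several steps and a defined alkene geometry, with the acid cis to the aryloxy group. A6 carries three identical benzyl ethers, so all differentiation is lost. They must be removed by hydrogenolysis before any prenyl group is present, and O7 must then be alkylated selectively among three hydroxyls.
- Comparison: seven to eight steps against four. The chosen route uses the differentiation already present in acacetin 1 and places its risk in a single step.

Key step: step 3

Remark: the target has no stereocentre and no stereogenic alkene, so no stereochemical control is required; acacetin 1 is taken as the commercial starting flavone.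

## Route

Step 1
Reactants: 1 acacetin (5,7-dihydroxy-2-(4-methoxyphenyl)-4H-chromen-4-one); 2 prenyl bromide (1-bromo-3-methylbut-2-ene)
Product: 3 5-hydroxy-2-(4-methoxyphenyl)-7-(3-methylbut-2-enyloxy)-4H-chromen-4-one
Conditions: 2 (1.1 equiv), K2CO3 (1.5 equiv), acetone, reflux
Reagents that add atoms: none
Why: Williamson ether synthesis by SN2 at the primary allylic bromide; K2CO3 ionises only the 7-hydroxyl, the most acidic one because it is conjugated with the C4 carbonyl, while the 5-hydroxyl stays locked in its hydrogen bond to that carbonyl and is not alkylated by a small excess of 2.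

Step 2
Reactants: 3 5-hydroxy-2-(4-methoxyphenyl)-7-(3-methylbut-2-enyloxy)-4H-chromen-4-one; 4 tert-butyldimethylsilyl chloride
Product: 5 5-(tert-butyldimethylsilyloxy)-2-(4-methoxyphenyl)-7-(3-methylbut-2-enyloxy)-4H-chromen-4-one
Conditions: NaH (1.2 equiv), THF/DMF, 0 °C; 4 (1.3 equiv), 0 °C → rt
Reagents that add atoms: none
Why: O-silylation of a phenoxide; NaH breaks the hydrogen-bonded chelate irreversibly and the sodium 5-phenoxide attacks silicon of 4, and the basic medium leaves the prenyl ether and the flavone untouched, whereas a strongly Lewis-acidic silylating agent would activate the C4 carbonyl and endanger the prenyl ether.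

Step 3
Reactants: 5 5-(tert-butyldimethylsilyloxy)-2-(4-methoxyphenyl)-7-(3-methylbut-2-enyloxy)-4H-chromen-4-one; 6 trimethyl borate
Product: 9 5-(tert-butyldimethylsilyloxy)-3-hydroxy-2-(4-methoxyphenyl)-7-(3-methylbut-2-enyloxy)-4H-chromen-4-one, via 3-lithioflavone 7 (not isolated), via C3 dimethyl boronate 8 (not isolated)
Conditions: LiN(iPr)2 (1.3 equiv), THF, −78 °C, 20 min; 6 (3 equiv), −78 → 0 °C; NaBO3·4H2O (3 equiv), THF/H2O, 0 °C → rt
Reagents that add atoms: sodium perborate tetrahydrate, NaBO3·4H2O, [Na+].[O-]OB=O.O.O.O.O
Why: The lithium amide coordinates to the C4 carbonyl and removes the adjacent C3–H at −78 °C, which is the known directed C3 lithiation of alkoxy-substituted flavones; the bulky silyl ether at O5 leaves the C3 side of the carbonyl as the site for lithium. The 3-lithioflavone 7 is captured by trimethyl borate 6 at the same temperature, before it can open ring C by expelling the O1 aryloxide, and the borate complex collapses to the dimethyl boronate 8. Perborate then adds to boron and C3 migrates from boron to oxygen with loss of hydroxide, as in any boronate oxidation; hydrolysis of the resulting borate ester frees the enol, which is flavonol 9. The closest known reaction type is the lithiation, borylation and oxidation sequence that converts protected flavones into flavonols. No ring is closed and no stereocentre is formed; the one new skeletal bond is C3–O. The step needs site selectivity for C3–H over the aryl hydrogens at C6 and C8 and the allylic OCH2 hydrogens, which the carbonyl-directed acidity of C3–H and the limited basicity of a dialkylamide should secure. It also needs an oxidant that spares the trisubstituted prenyl alkene, which the nucleophilic perborate does. Boronate 8 is oxidised without isolation because boron on the enol-ether-like C3 would be lost by protonolysis on storage or chromatography.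

Step 4
Reactants: 9 5-(tert-butyldimethylsilyloxy)-3-hydroxy-2-(4-methoxyphenyl)-7-(3-methylbut-2-enyloxy)-4H-chromen-4-one
Product: 10 3,5-dihydroxy-2-(4-methoxyphenyl)-7-(3-methylbut-2-enyloxy)-4H-chromen-4-one
Conditions: Bu4NF (1.2 equiv), AcOH (1.2 equiv), THF, 0 °C
Reagents that add atoms: none
Why: Fluoride-induced desilylation; fluoride adds to silicon and expels the 5-aryloxide, which the AcOH buffer protonates to the chelated phenol, the buffer keeps the flavonol from standing as its air-sensitive anion, and the prenyl and methyl ethers do not react with fluoride.

## Compound list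

1 | acacetin, 5,7-dihydroxy-2-(4-methoxyphenyl)-4H-chromen-4-one | COc1ccc(cc1)-c1cc(=O)c2c(O)cc(O)cc2o1 | starting material
2 | prenyl bromide, 1-bromo-3-methylbut-2-ene | CC(C)=CCBr | starting material
3 | 5-hydroxy-2-(4-methoxyphenyl)-7-(3-methylbut-2-enyloxy)-4H-chromen-4-one | CC(C)=CCOc1cc(O)c2c(c1)oc(cc2=O)-c1ccc(OC)cc1 | intermediate
4 | tert-butyldimethylsilyl chloride | CC(C)(C)[Si](C)(C)Cl | starting material
5 | 5-(tert-butyldimethylsilyloxy)-2-(4-methoxyphenyl)-7-(3-methylbut-2-enyloxy)-4H-chromen-4-one | CC(C)=CCOc1cc(O[Si](C)(C)C(C)(C)C)c2c(c1)oc(cc2=O)-c1ccc(OC)cc1 | intermediate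
6 | trimethyl borate | COB(OC)OC | starting material
7 | 3-lithio derivative of 5, [5-(tert-butyldimethylsilyloxy)-2-(4-methoxyphenyl)-7-(3-methylbut-2-enyloxy)-4-oxo-4H-chromen-3-yl]lithium (not isolated) | CC(C)=CCOc1cc(O[Si](C)(C)C(C)(C)C)c2c(c1)oc(c([Li])c2=O)-c1ccc(OC)cc1 | intermediate
8 | dimethyl [5-(tert-butyldimethylsilyloxy)-2-(4-methoxyphenyl)-7-(3-methylbut-2-enyloxy)-4-oxo-4H-chromen-3-yl]boronate (not isolated) | CC(C)=CCOc1cc(O[Si](C)(C)C(C)(C)C)c2c(c1)oc(c(B(OC)OC)c2=O)-c1ccc(OC)cc1 | intermediate
9 | 5-(tert-butyldimethylsilyloxy)-3-hydroxy-2-(4-methoxyphenyl)-7-(3-methylbut-2-enyloxy)-4H-chromen-4-one | CC(C)=CCOc1cc(O[Si](C)(C)C(C)(C)C)c2c(c1)oc(c(O)c2=O)-c1ccc(OC)cc1 | intermediate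
10 | 3,5-dihydroxy-2-(4-methoxyphenyl)-7-(3-methylbut-2-enyloxy)-4H-chromen-4-one | COc1ccc(-c2oc3cc(OCC=C(C)C)cc(O)c3c(=O)c2O)cc1 | target

## Step count and least certain steps

Total step count: 4. Longest linear sequence: 4 steps, from acacetin 1.

**Step 3 (key step).** Several processes could divert it:
- incomplete metalation, or hydride transfer from the amide to the C4 carbonyl in place of deprotonation;
- ring opening of the 3-lithio species by elimination of the ring oxygen if it warms before the borate captures it;
- protonolysis of the C–B bond before oxidation, which would return 5;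
- over-oxidation of the flavonol anion by excess peroxide.

Loss of the silyl group during the basic oxidation would be harmless, since it only advances material to 10.

The fallback sets out from acacetin 1 and comes back to the route at target 10, placing an electrophilic oxidation before any prenyl group is present. Both hydroxyls of 1 would be benzylated (benzyl bromide, K2CO3, DMF, 80 °C) to give 5,7-bis(benzyloxy)-2-(4-methoxyphenyl)-4H-chromen-4-one F1. Dimethyldioxirane in acetone/CH2Cl2 at 0 °C would epoxidise C2=C3 to racemic 5,7-bis(benzyloxy)-2,3-epoxy-2-(4-methoxyphenyl)chroman-4-one F2. Without isolation, a catalytic amount of p-toluenesulfonic acid would open it to 5,7-bis(benzyloxy)-3-hydroxy-2-(4-methoxyphenyl)-4H-chromen-4-one F3. Hydrogenolysis (H2, Pd/C, EtOAc/MeOH) would give 3,5,7-trihydroxy-2-(4-methoxyphenyl)-4H-chromen-4-one F4. One equivalent of prenyl bromide 2 with K2CO3 in acetone would then alkylate the most acidic 7-hydroxyl to give 10. The price is five operations and a final alkylation that must distinguish O7 from O3.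

**Step 2.** The most likely failures are incomplete silylation of the chelated hydroxyl and loss of the silyl ether, which sits peri to the carbonyl, during chromatography or before the metalation is complete.

The fallback sets out from 3 and comes back at target 10, replacing the silyl ether with an acetal that is installed by alkylation and still removed by fluoride. The sodium phenoxide of 3 (NaH, DMF, 0 °C) would be alkylated with 2-(trimethylsilyl)ethoxymethyl chloride to give 2-(4-methoxyphenyl)-7-(3-methylbut-2-enyloxy)-5-{[2-(trimethylsilyl)ethoxy]methoxy}-4H-chromen-4-one F5. The conditions of step 3 would lead through the 3-lithio derivative F6 and the C3 dimethyl boronate F7, neither isolated, to 3-hydroxy-2-(4-methoxyphenyl)-7-(3-methylbut-2-enyloxy)-5-{[2-(trimethylsilyl)ethoxy]methoxy}-4H-chromen-4-one F8. Bu4NF in THF at 50 °C under argon would then fragment the acetal and give 10.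

**Step 1.** The ambident phenoxide could be alkylated at carbon (C6 or C8), and excess bromide could alkylate O5; the poor solubility of 1 in acetone could also slow the reaction and favour these side paths.

The fallback sets out from 1 and comes back at 3 by a Mitsunobu reaction: 3-methylbut-2-en-1-ol, PPh3 and diisopropyl azodicarboxylate in THF/DMF at 0 °C. It etherifies only the more acidic, unchelated 7-hydroxyl and forms no free phenoxide, so C-alkylation is not expected. No compound outside the list is made (entry F0).

## Further compounds

F1 | step 3 | 5,7-bis(benzyloxy)-2-(4-methoxyphenyl)-4H-chromen-4-one | COc1ccc(cc1)-c1cc(=O)c2c(OCc3ccccc3)cc(OCc3ccccc3)cc2o1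
F2 | step 3 | racemic 5,7-bis(benzyloxy)-2,3-epoxy-2-(4-methoxyphenyl)chroman-4-one (cis ring fusion, not isolated) | COc1ccc(cc1)C12OC1C(=O)c1c(OCc3ccccc3)cc(OCc3ccccc3)cc1O2
F3 | step 3 | 5,7-bis(benzyloxy)-3-hydroxy-2-(4-methoxyphenyl)-4H-chromen-4-one | COc1ccc(cc1)-c1oc2cc(OCc3ccccc3)cc(OCc3ccccc3)c2c(=O)c1O
F4 | step 3 | 3,5,7-trihydroxy-2-(4-methoxyphenyl)-4H-chromen-4-one (kaempferide) | COc1ccc(cc1)-c1oc2cc(O)cc(O)c2c(=O)c1O
F5 | step 2 | 2-(4-methoxyphenyl)-7-(3-methylbut-2-enyloxy)-5-{[2-(trimethylsilyl)ethoxy]methoxy}-4H-chromen-4-one | CC(C)=CCOc1cc(OCOCC[Si](C)(C)C)c2c(c1)oc(cc2=O)-c1ccc(OC)cc1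
F6 | step 2 | 3-lithio derivative of F5 (not isolated) | CC(C)=CCOc1cc(OCOCC[Si](C)(C)C)c2c(c1)oc(c([Li])c2=O)-c1ccc(OC)cc1
F7 | step 2 | C3 dimethyl boronate of F5 (not isolated) | CC(C)=CCOc1cc(OCOCC[Si](C)(C)C)c2c(c1)oc(c(B(OC)OC)c2=O)-c1ccc(OC)cc1
F8 | step 2 | 3-hydroxy-2-(4-methoxyphenyl)-7-(3-methylbut-2-enyloxy)-5-{[2-(trimethylsilyl)ethoxy]methoxy}-4H-chromen-4-one | CC(C)=CCOc1cc(OCOCC[Si](C)(C)C)c2c(c1)oc(c(O)c2=O)-c1ccc(OC)cc1
F0 | step 1 | none | none
A1 | alternative 1 | 5,7-dihydroxy-3-(methoxymethoxy)-2-(4-methoxyphenyl)-4H-chromen-4-one | COCOc1c(-c2ccc(OC)cc2)oc2cc(O)cc(O)c2c1=O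
A2 | alternative 1 | 5-bromo-3-(methoxymethoxy)-2-(4-methoxyphenyl)-4H-pyran-4-one | COCOc1c(-c2ccc(OC)cc2)occ(Br)c1=O
A3 | alternative 1 | 1-methoxy-1,3-bis(trimethylsilyloxy)buta-1,3-diene (either geometry at the ketene acetal serves) | COC(O[Si](C)(C)C)=CC(=C)O[Si](C)(C)C
A4 | alternative 2 | 5-hydroxy-2-(4-methoxyphenyl)-4-oxo-4H-chromene-3,7-diyl bis(2,2-dimethylpropanoate) | COc1ccc(cc1)-c1oc2cc(OC(=O)C(C)(C)C)cc(O)c2c(=O)c1OC(=O)C(C)(C)C
A5 | alternative 2 | 2-(4-methoxyphenyl)-4-oxo-4H-chromene-3,7-diyl bis(2,2-dimethylpropanoate) | COc1ccc(cc1)-c1oc2cc(OC(=O)C(C)(C)C)ccc2c(=O)c1OC(=O)C(C)(C)C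
A6 | alternative 3 | 3,5,7-tris(benzyloxy)-2-(4-methoxyphenyl)-4H-chromen-4-one | COc1ccc(cc1)-c1oc2cc(OCc3ccccc3)cc(OCc3ccccc3)c2c(=O)c1OCc1ccccc1
A7 | alternative 3 | (E)-2-(benzyloxy)-3-[3,5-bis(benzyloxy)phenoxy]-3-(4-methoxyphenyl)prop-2-enoic acid | OC(=O)/C(OCc1ccccc1)=C(\Oc1cc(OCc2ccccc2)cc(OCc2ccccc2)c1)c1ccc(OC)cc1
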